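If substrate leaves by two routes, one using reagent and one not, divide one rate by the other so that time drops out.

| flask | substrate | reagent | remark | time |
|---|---|---|---|---|
| winter | 0.087 M | 0.25 M | run made earlier |  |
| summer | 0.59 M | 0.25 M | run made earlier |  |
| autumn | 0.10 M | 0.65 M | run made earlier |  |
| north | 0.10 M | 0.250 M |  | 1.5 h |
| north-west | 0.060 M | 0.400 M |  | 1.5 h |
| south | 0.40 M | 0.800 M |  | 1.5 h |
| east | 0.10 M | 1.00 M |  | 1.5 h |

| run | time / min | target / % | substrate / % |
|---|---|---|---|
| winter | 4.00 | 10 | 87 |
| winter | 8.00 | 17 | 77 |
| winter | 20.0 | 35 | 51 |
| winter | 50.0 | 50 | 20 |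
| summer | 12.0 | 17 | 69 |
| summer | 25.0 | 24 | 48 |
| summer | 30.0 | 28 | 49 |
| summer | 50.0 | 31 | 35 |
| autumn | 6.00 | 31 | 63 |
| autumn | 15.0 | 53 | 31 |
| autumn | 30.0 | 74 | 13 |
| autumn | 50.0 | 77 | 3 |

(standard deviation of a reading: 2 percentage points)

- the earlier runs were read with a standard deviation of 2 percentage points
- candidate steps: substrate + reagent <-> target; substrate -> intermediate A; intermediate A <-> intermediate B; reagent + intermediate A <-> intermediate C; reagent + intermediate B <-> intermediate D

1. the flasks by amount of target, in percent of the substrate charged, highest first, at 1.5 h (north / north-west / south / east)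
2. the amount of target, in percent of the substrate charged of the flask you put first, at 1.5 h
3. the amount of target, in percent of the substrate charged of the flask you put last, at 1.5 h

Take the candidate steps in turn: substrate with reagent gives target, substrate by itself gives intermediate A, and intermediates B, C and D lie downstream of intermediate A. So target per substrate lost is reagent over reagent plus a constant.

Read that constant from the last winter reading. Target stands at 50% and substrate at 20%, so 30.0% went elsewhere, at a mean reagent of 0.228 M, the charge less half the target formed. This gives 0.137 M for the crossover reagent, the concentration at which both routes run equally, a selectivity factor written as a concentration. The last autumn reading gives 0.159 M.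

But the share applies to lost substrate, so check the clock. Winter substrate decays at 0.0322 min⁻¹, so extrapolate that first-order decay to north, charged close to winter, and take as an estimate, not a reading, a loss of 94.5% by 1.5 h. East holds more reagent than autumn, whose substrate reads 3% at 50.0 min, so count east as fully converted.

Take mean reagent as the charge less half the substrate charge: east 0.950 M, south 0.600 M, north-west 0.370 M, north 0.200 M. Rank them so. My reckoning gives east 87.4% and north 56.1%.

The forecast, reckoning “target ≈ selectivity at average reagent”, gives east > south > north-west > north, with 86% and 57%, against my figures just stated.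

The flasks give east > south > north-west > north, with 87.2% and 58.1%.

    substrate + reagent ⇌ target (K = 100 M⁻¹, k = 0.100 M⁻¹ min⁻¹)
    substrate → intermediate A (k = 0.0120 min⁻¹)
    intermediate A ⇌ intermediate B (K = 1.80, k = 0.0120 min⁻¹)
    reagent + intermediate A ⇌ intermediate C (K = 3.00 M⁻¹, k = 0.0870 M⁻¹ min⁻¹)
    reagent + intermediate B ⇌ intermediate D (K = 2.40 M⁻¹, k = 0.0480 M⁻¹ min⁻¹)

Carry the crossover reagent of 0.137 M to a neighbour of north charged with 0.40 M of substrate, reagent and time held. Reagent is now the limiting reagent, its charge being smaller than the substrate's. This flask ends with 23.3% of its own reagent and 15.1% of its substrate, so its mean reagent is 0.154 M. The share to target is then 52.9%, which makes 44.9% target. The neighbour holds 42.6%.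

Readings and results come from a simulation for an exercise; noise was put on by code.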